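**Retrosynthetic overview**

1. The carbocycle is numbered C1 (ester carbon), C2=C3 (CH3 on C3), C4, C5, C6 (carbinol), C7 (isopropyl), C8, C9, C10 (quaternary, CH3); the seven-membered ring is C1–C6 plus C10 and the five-membered ring is C6–C10. The plan rests on C2, the only ring methine lying between oxygenated C1 and methylated C3. Taking it out leaves a 2-methylcyclohexanone (ring C1, C3, C4, C5, C6, C10) inside a cis-hydrindane, and its ketone can enolise only toward C3 because C10 carries no hydrogen.
2. Target 18 ⇒ acylation of diol 16 ⇒ reduction of enone 15 directed by the C6 hydroxyl ⇒ one-carbon ring expansion of silyl enol ether 11 (C1–C2 and C2–C3 made, C1–C3 broken).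
3. 11 ⇒ C3 methylation and silylation of hydrindanone 8 ⇒ oxidation and hydrogenation of ene adduct 6 ⇒ carbonyl-ene closure (C6–C7) of hydroxy ketone 5.
4. 5 ⇒ enzymatic desymmetrisation of prochiral dione 4 (fixes C10) ⇒ Michael addition to acrolein and Wittig olefination from 2-methylcyclohexane-1,3-dione 1.
5. Ring order: the six-membered ring is bought, the five-membered ring is closed in step 4, and the six-membered ring is expanded to the seven-membered ring in step 10.

Key step: step 10

Assumption: a ketoreductase with the required preference between the two enantiotopic carbonyls of 4 is found by panel screening. Compound 5 is drawn as the 2R,3S isomer; the C1 carbinol is oxidised in step 6, so only the configuration at C10 has to be right. Target locants are used for all intermediates (C2 does not exist before step 10).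

**Route**

Step 1
Reactants: 1 (2-methylcyclohexane-1,3-dione); 2 (acrolein)
Product: 3 keto aldehyde 3-(1-methyl-2,6-dioxocyclohexyl)propanal
Conditions: acrolein (1.5 equiv), H2O, rt
Reagents that add atoms: none
Why: Michael addition of the acidic 2-alkyl-1,3-dione to acrolein in water builds quaternary C10 and the C9–C8–C7 chain without the O-alkylation that troubles unactivated alkyl halides, and no stereocentre arises because C10 is still prochiral.

Step 2
Reactants: 3 (keto aldehyde)
Product: 4 dione 2-methyl-2-(4-methylpent-3-en-1-yl)cyclohexane-1,3-dione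
Conditions: i-PrPPh3I (1.1 equiv), n-BuLi (1.05 equiv), THF, 0 °C; then 3, −78 → 0 °C
Reagents that add atoms: isopropyltriphenylphosphonium iodide, CC(C)[P+](c1ccccc1)(c1ccccc1)c1ccccc1.[I-]
Why: Wittig olefination with one equivalent of the non-stabilised isopropylidene ylide at low temperature should take the aldehyde only, since both ring ketones flank the quaternary carbon and react far more slowly, and it installs the trisubstituted alkene that serves as the ene donor.

Step 3
Reactants: 4 (prochiral dione)
Product: 5 hydroxy ketone (2R,3S)-3-hydroxy-2-methyl-2-(4-methylpent-3-en-1-yl)cyclohexan-1-one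
Conditions: ketoreductase, NADP+ (cat.), i-PrOH, phosphate buffer pH 7, DMSO (5%), 30 °C
Reagents that add atoms: none
Why: Enzymatic desymmetrising carbonyl reduction of a 2,2-disubstituted cyclohexane-1,3-dione is well established; the enzyme's choice of one enantiotopic carbonyl (which becomes C1) sets quaternary C10 as R, and the hydride face sets the temporary C1 carbinol.

Step 4
Reactants: 5 (hydroxy ketone)
Product: 6 ene adduct (1R,3aR,4S,7aS)-3a-methyl-1-(prop-1-en-2-yl)octahydro-1H-indene-4,7a-diol
Conditions: Me2AlCl (3 equiv), CH2Cl2, −78 → 0 °C; then 1 M HCl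
Reagents that add atoms: none
Why: In this Lewis-acid-promoted intramolecular carbonyl-ene reaction the first equivalent of Me2AlCl converts the C1 hydroxyl into its aluminium alkoxide and further reagent activates the C6 ketone, C7 bonds to C6 from the face that carries the tether so the ring fusion must be cis (C6–OH cis to C10–CH3), and the six-membered transition state that passes an allylic methyl hydrogen to the carbonyl oxygen places the isopropenyl group at C7 cis to the new hydroxyl.

Step 5
Reactants: 6 (ene adduct)
Product: 7 saturated diol (1R,3aR,4S,7aS)-3a-methyl-1-(propan-2-yl)octahydro-1H-indene-4,7a-diol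
Conditions: H2 (1 atm), PtO2, EtOAc, rt
Reagents that add atoms: none
Why: Catalytic hydrogenation of the unhindered 1,1-disubstituted alkene over PtO2, chosen over palladium to suppress migration of the double bond to the C7-exocyclic position that would endanger C7, creates no stereocentre.

Step 6
Reactants: 7 (saturated diol)
Product: 8 hydrindanone (1R,3aS,7aS)-7a-hydroxy-3a-methyl-1-(propan-2-yl)octahydro-4H-inden-4-one
Conditions: Dess–Martin periodinane (1.3 equiv), CH2Cl2, 0 °C → rt
Reagents that add atoms: none
Why: Dess–Martin oxidation turns the secondary C1 carbinol into the ketone under non-basic conditions, the tertiary C6 alcohol cannot be oxidised, and the beta-hydroxy ketone cannot dehydrate into conjugation because C10 is quaternary.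

Step 7
Reactants: 8 (hydrindanone)
Product: 9 silyl ether (1R,3aS,7aS)-3a-methyl-1-(propan-2-yl)-7a-[(trimethylsilyl)oxy]octahydro-4H-inden-4-one
Conditions: 1-(trimethylsilyl)imidazole (2 equiv), CH2Cl2, rt
Reagents that add atoms: 1-(trimethylsilyl)imidazole, C[Si](C)(C)n1ccnc1
Why: O-Silylation with the silyl imidazole caps the hindered tertiary C6 hydroxyl without enolising the ketone, so that the enolate chemistry that follows cannot open the C6–C10 bond by retro-aldol through a free alkoxide.

Step 8
Reactants: 9 (silyl ether)
Product: 10 methyl ketone (1R,3aS,7aS)-3a,5-dimethyl-1-(propan-2-yl)-7a-[(trimethylsilyl)oxy]octahydro-4H-inden-4-one (both C3 epimers)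
Conditions: LiN(i-Pr)2 (1.1 equiv), THF, −78 °C; CH3I (3 equiv), DMPU, −78 → −20 °C
Reagents that add atoms: iodomethane, CI
Why: Enolate alkylation is regiochemically unambiguous because the ketone has alpha hydrogens only at C3, and the new C3 centre may form as a mixture of epimers since it becomes sp2 in step 9.

Step 9
Reactants: 10 (methyl ketone)
Product: 11 silyl enol ether (1R,3aS,7aS)-3a,5-dimethyl-1-(propan-2-yl)-4,7a-bis[(trimethylsilyl)oxy]-2,3,3a,6,7,7a-hexahydro-1H-indene
Conditions: TMSOTf (1.5 equiv), Et3N (3 equiv), CH2Cl2, 0 °C → rt
Reagents that add atoms: trimethylsilyl trifluoromethanesulfonate, C[Si](C)(C)OS(=O)(=O)C(F)(F)F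
Why: Silyl enol ether formation by soft enolisation can give only the fully substituted C1=C3 isomer, again because C10 bears no hydrogen, and it removes the C3 stereocentre.

Step 10
Reactants: 11 (silyl enol ether)
Product: 14 hydroazulene enone C6 trimethylsilyl ether, via siloxycyclopropane 12 (not isolated), via beta-chloro ketone 13 (not isolated)
Conditions: Et2Zn (3 equiv), CH2I2 (3 equiv), PhMe, 0 °C → rt; pyridine, filter, solvent switch to DMF; FeCl3 (2.5 equiv), 0 °C → rt; then NaOAc, MeOH, reflux (crude intermediates carried through)
Reagents that add atoms: diiodomethane, ICI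
Why: The Furukawa zinc carbenoid transfers CH2 in a concerted syn addition to the electron-rich C1=C3 enol ether and gives the 1-siloxybicyclo[4.1.0]heptane 12, forming C1–C2 and C2–C3. FeCl3 (trivalent iron) then replaces silicon on the cyclopropanol oxygen and oxidises it by one electron to an oxygen-centred radical whose beta-scission breaks the internal C1–C3 bond to give the C1 ketone and the tertiary C3 radical, a second FeCl3 hands chlorine to that radical (13), and NaOAc removes HCl by enolisation toward C2 and loss of chloride, leaving C2=C3 in conjugation. The closest known reaction is the Saegusa–Ito FeCl3 one-carbon ring expansion of cycloalkanone silyl enol ethers to cycloalk-2-enones, run on the Furukawa–Simmons–Smith adduct. The seven-membered ring is not closed end to end: the three-membered ring C1–C2–C3 closes by [2+1] addition and the seven-membered ring appears when the bond shared by the three- and six-membered rings is cleaved. No stereocentre is created, because C1 and C3 both end as sp2 carbons and the face of carbenoid attack is therefore irrelevant, while C6, C7 and C10 are untouched. The step needs regiocontrol twice and the substrate provides it: the enol ether can only be C1=C3 because C10 is quaternary, and scission of the ring bond releases a tertiary radical at methyl-bearing C3 whereas scission of C1–C2 would give a primary one; no other alkene is present and the C6 hydroxyl is masked.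

Step 11
Reactants: 14 (enone silyl ether)
Product: 15 hydroxy enone (1R,3aS,8aS)-8a-hydroxy-3a,6-dimethyl-1-(propan-2-yl)-2,3,3a,7,8,8a-hexahydroazulen-4(1H)-one
Conditions: 1 M aq. HCl, THF, 0 °C → rt
Reagents that add atoms: none
Why: Acidic silyl ether hydrolysis frees the C6 hydroxyl needed for the next step without generating an alkoxide that could add across the ring to C3 or undergo retro-aldol, and any material already desilylated in step 10 converges here.

Step 12
Reactants: 15 (hydroxy enone)
Product: 16 diol (1R,3aR,4R,8aS)-3a,6-dimethyl-1-(propan-2-yl)-1,2,3,3a,4,7,8,8a-octahydroazulene-4,8a-diol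
Conditions: Me4NBH(OAc)3 (5 equiv), MeCN/AcOH (1:1), −30 °C → rt
Reagents that add atoms: none
Why: In this Evans–Saksena hydroxyl-directed reduction the C6 hydroxyl exchanges onto boron and the bound hydride is delivered intramolecularly to C1 on the face of the C6 oxygen, so the new C1 hydroxyl ends trans to the C6 hydroxyl and the C10 methyl (C1 = R), while the free reagent is too weak to reduce the enone intermolecularly, which also enforces 1,2-addition.

Step 13
Reactants: 16 (diol); 17 (4-methoxybenzoyl chloride)
Product: 18 target (1R,3aR,4R,8aS)-8a-hydroxy-3a,6-dimethyl-1-(propan-2-yl)-1,2,3,3a,4,7,8,8a-octahydroazulen-4-yl 4-methoxybenzoate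
Conditions: 17 (1.5 equiv), DMAP (cat.), pyridine, CH2Cl2, 0 °C → rt
Reagents that add atoms: none
Why: DMAP-catalysed acylation esterifies the secondary allylic C1 hydroxyl while the tertiary ring-fusion C6 hydroxyl is too hindered to react, leaving all four stereocentres unchanged.

**Compound list**

1 | 2-methylcyclohexane-1,3-dione | CC1C(=O)CCCC1=O | starting material
2 | acrolein (prop-2-enal) | C=CC=O | starting material
3 | 3-(1-methyl-2,6-dioxocyclohexyl)propanal | CC1(CCC=O)C(=O)CCCC1=O | intermediate
4 | 2-methyl-2-(4-methylpent-3-en-1-yl)cyclohexane-1,3-dione | CC(C)=CCCC1(C)C(=O)CCCC1=O | intermediate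
5 | (2R,3S)-3-hydroxy-2-methyl-2-(4-methylpent-3-en-1-yl)cyclohexan-1-one | O=C1CCC[C@H](O)[C@@]1(C)CCC=C(C)C | intermediate
6 | (1R,3aR,4S,7aS)-3a-methyl-1-(prop-1-en-2-yl)octahydro-1H-indene-4,7a-diol; cis-fused, with C1–OH, C6–OH, C10–CH3 and C7-isopropenyl on one face | O[C@H]1CCC[C@]2(O)[C@@H](C(C)=C)CC[C@]12C | intermediate
7 | (1R,3aR,4S,7aS)-3a-methyl-1-(propan-2-yl)octahydro-1H-indene-4,7a-diol | O[C@H]1CCC[C@]2(O)[C@@H](C(C)C)CC[C@]12C | intermediate
8 | (1R,3aS,7aS)-7a-hydroxy-3a-methyl-1-(propan-2-yl)octahydro-4H-inden-4-one | O=C1CCC[C@]2(O)[C@@H](C(C)C)CC[C@]12C | intermediate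
9 | (1R,3aS,7aS)-3a-methyl-1-(propan-2-yl)-7a-[(trimethylsilyl)oxy]octahydro-4H-inden-4-one | O=C1CCC[C@]2(O[Si](C)(C)C)[C@@H](C(C)C)CC[C@]12C | intermediate
10 | (1R,3aS,7aS)-3a,5-dimethyl-1-(propan-2-yl)-7a-[(trimethylsilyl)oxy]octahydro-4H-inden-4-one, mixture of epimers at the new methyl-bearing carbon (C3) | O=C1C(C)CC[C@]2(O[Si](C)(C)C)[C@@H](C(C)C)CC[C@]12C | intermediate
11 | (1R,3aS,7aS)-3a,5-dimethyl-1-(propan-2-yl)-4,7a-bis[(trimethylsilyl)oxy]-2,3,3a,6,7,7a-hexahydro-1H-indene (C1=C3 silyl enol ether, C6 silyl ether) | C[Si](C)(C)OC1=C(C)CC[C@]2(O[Si](C)(C)C)[C@@H](C(C)C)CC[C@]12C | intermediate (key-step precursor)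
12 | siloxycyclopropane: compound 11 with CH2 (C2) bridging C1 and C3; either face of addition, C6, C7 and C10 as in 11 | C[Si](C)(C)OC12CC1(C)CC[C@]1(O[Si](C)(C)C)[C@@H](C(C)C)CC[C@]21C | intermediate (not isolated)
13 | beta-chloro ketone: seven-membered C1 ketone with chlorine and methyl on C3, C6 silyl ether retained | O=C1CC(C)(Cl)CC[C@]2(O[Si](C)(C)C)[C@@H](C(C)C)CC[C@]12C | intermediate (not isolated)
14 | (1R,3aS,8aS)-3a,6-dimethyl-1-(propan-2-yl)-8a-[(trimethylsilyl)oxy]-2,3,3a,7,8,8a-hexahydroazulen-4(1H)-one | O=C1C=C(C)CC[C@]2(O[Si](C)(C)C)[C@@H](C(C)C)CC[C@]12C | intermediate (key-step product)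
15 | (1R,3aS,8aS)-8a-hydroxy-3a,6-dimethyl-1-(propan-2-yl)-2,3,3a,7,8,8a-hexahydroazulen-4(1H)-one | O=C1C=C(C)CC[C@]2(O)[C@@H](C(C)C)CC[C@]12C | intermediate
16 | (1R,3aR,4R,8aS)-3a,6-dimethyl-1-(propan-2-yl)-1,2,3,3a,4,7,8,8a-octahydroazulene-4,8a-diol; C1–OH trans to C6–OH and C10–CH3 | O[C@@H]1C=C(C)CC[C@]2(O)[C@@H](C(C)C)CC[C@]12C | intermediate
17 | 4-methoxybenzoyl chloride | COc1ccc(cc1)C(Cl)=O | starting material
18 | (1R,3aR,4R,8aS)-8a-hydroxy-3a,6-dimethyl-1-(propan-2-yl)-1,2,3,3a,4,7,8,8a-octahydroazulen-4-yl 4-methoxybenzoate | COc1ccc(C(=O)O[C@@H]2C=C(C)CC[C@]3(O)[C@@H](C(C)C)CC[C@]23C)cc1 | target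

**Step count and risks**

Total steps: 13. Longest linear sequence: 13 steps (from 1).

Steps most likely to fail:

1. Step 10 (ring expansion). Methylene transfer to the crowded, fully substituted enol ether beside quaternary C10 may stall. The oxidative opening may also leak through cleavage of the outer C1–C2 bond or through elimination of the tertiary chloride away from conjugation. The fallback sets out from 11 and returns at 14. Compound 11 is treated with CHBr3 and KOt-Bu in pentane at −20 °C, where the far more electrophilic dibromocarbene should add to C1=C3 and give the dibromo(siloxy)cyclopropane F1. Warming F1 in toluene with pyridine should ionise one C–Br bond with disrotatory opening of the C1–C3 bond, a cyclopropyl-to-allyl cation opening that can break only the ring-fusion bond, and loss of the silyl group then gives the 2-bromo enone F2. The vinylic bromide of F2 is removed by palladium-catalysed formate hydrogenolysis (Pd(OAc)2, PPh3, HCO2H, Et3N, DMF, 60 °C), which gives 14.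

2. Step 4 (carbonyl-ene closure). The aluminium-bound zwitterion may not collapse cleanly by hydrogen transfer: chloride capture at the tertiary cation, methyl transfer from aluminium to C6, or erosion of the cis relationship at C6/C7 are the likely leaks. The fallback sets out from 5 and returns at 7. The closure is run deliberately as a Prins cyclisation with chloride capture (MeAlCl2, CH2Cl2, −78 °C). The tether still dictates the attacked face of C6, so the cis-fused chloro diol F3 should form, with chloride handed over from the metal on the C6 oxygen. Radical dechlorination of F3 (Bu3SnH, AIBN, benzene, 80 °C) gives 7 directly and makes step 5 unnecessary.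

3. Step 12 (directed reduction). Exchange of the hindered tertiary C6 hydroxyl onto boron may be slow, so that hydride delivery is inefficient and facial or 1,2-selectivity erodes. The fallback sets out from 15 and returns at 18. Compound 15 is reduced under Luche conditions (NaBH4, CeCl3·7H2O, MeOH, −78 °C), which is reliably 1,2-selective and is expected to attack the face away from C10–CH3 and C6–OH, giving mainly the C1-epimeric cis-diol F4. F4 is esterified with inversion at C1 by a Mitsunobu reaction with 4-methoxybenzoic acid (PPh3, DIAD, PhMe), which gives 18 directly; displacement at this hindered allylic carbon is the weak point of the fallback. Any 16 formed alongside is acylated as in step 13.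

**Further compounds**

F1 | step 10 | dibromo(siloxy)cyclopropane: compound 11 with CBr2 bridging C1 and C3 | C[Si](C)(C)OC12C(Br)(Br)C1(C)CC[C@]1(O[Si](C)(C)C)[C@@H](C(C)C)CC[C@]21C
F2 | step 10 | 2-bromo enone: compound 14 with bromine on C2 | O=C1C(Br)=C(C)CC[C@]2(O[Si](C)(C)C)[C@@H](C(C)C)CC[C@]12C
F3 | step 4 | chloro diol: compound 7 with chlorine on the central isopropyl carbon (2-chloropropan-2-yl at C7) | O[C@H]1CCC[C@]2(O)[C@@H](C(C)(C)Cl)CC[C@]12C
F4 | step 12 | (1R,3aR,4S,8aS)-3a,6-dimethyl-1-(propan-2-yl)-1,2,3,3a,4,7,8,8a-octahydroazulene-4,8a-diol (C1 epimer of 16, cis-diol) | O[C@H]1C=C(C)CC[C@]2(O)[C@@H](C(C)C)CC[C@]12C
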